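**Plan**
Labels: ring B is the central arene. B1 bears the butyryl group, B2, B4 and B6 bear the hydroxyls, and B3 and B5 bear the CH2 bridges. Rings A and C are the two identical 2-butanoyl-4,4-dimethylcyclohexadienone units.
Enabling feature: B2-B3-B4-B5-B6 plus both bridge CH2 groups form the chain of a 2,4-disubstituted 3-oxopentanedioate (B2 and B6 are the ester carbons, B4 the ketone). B1 with its butyryl group is pentan-2-one seen from its methyl carbon.
Cuts, in retrosynthetic order: two enol O-CH3 bonds (protection), B1-B2 and B1-B6 (double Claisen), the two bridge-CH2 to B3/B5 bonds (Michael addition), the ring-CH2 bond of each outer ring (Mannich), the two C-CH3 bonds, and the aryl-acyl bond.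
Forward order: rings A and C are made first, from phloroglucinol, by acylation and dearomatising gem-dimethylation. Two copies are then attached to dimethyl 3-oxopentanedioate, and ring B is closed last around the methyl carbon of pentan-2-one.
Stereochemistry: the target has no stereocentre. The two methine centres created in the alkylation are labile, are carried as a mixture, and vanish when B3 and B5 become aromatic.

Key step: step 6

Assumption: all enolised triketone rings are drawn in the tautomer used in the target SMILES; other tautomers are the same compounds.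
Assumption: in step 5 the methyl group is drawn on the enol oxygen next to the CMe2 carbon. The isomer methylated at the other oxygen of the same vinylogous acid would lock the bridge equally and give the same enol in step 7, so it could be carried along.

Step 1
Reactants: 1 phloroglucinol; 2 butanoyl chloride
Product: 3 1-(2,4,6-trihydroxyphenyl)butan-1-one
Conditions: AlCl3 (3.5 equiv), CH2Cl2/MeNO2, 0 to 40 °C; ice, 1 M HCl
Reagents that add atoms: none
Why: Friedel-Crafts acylation of a very electron-rich benzene, which should stop after one acyl group because the chelated aryl ketone deactivates the ring.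

Step 2
Reactants: 3 1-(2,4,6-trihydroxyphenyl)butan-1-one
Product: 4 2-butanoyl-3,5-dihydroxy-4,4-dimethylcyclohexa-2,5-dien-1-one
Conditions: NaOMe (3 equiv), MeI (2.2 equiv), MeOH, 0 °C to rt; 1 M HCl
Reagents that add atoms: iodomethane, CI
Why: Alkylative dearomatisation of an acylphloroglucinolate, in which the carbon that took the first methyl group is the most nucleophilic and takes the second, after which the strongly acidic product rests as a poorly nucleophilic anion and can be separated from lower and higher C-methyl homologues.

Step 3
Reactants: 4 2-butanoyl-3,5-dihydroxy-4,4-dimethylcyclohexa-2,5-dien-1-one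
Product: 5 2-butanoyl-6-[(dimethylamino)methyl]-3,5-dihydroxy-4,4-dimethylcyclohexa-2,5-dien-1-one
Conditions: 37% aq CH2O (1.1 equiv), 40% aq Me2NH (1.3 equiv), EtOH, 0 °C to rt
Reagents that add atoms: formaldehyde, C=O; dimethylamine, CNC
Why: Mannich reaction at C6, the only ring carbon that still bears hydrogen and the alpha carbon of a vinylogous acid, with the amine in excess so that the aminomethyl compound, expected to separate as its zwitterion, is not carried on to the methylene-bridged dimer.

Step 4
Reactants: 5 2-butanoyl-6-[(dimethylamino)methyl]-3,5-dihydroxy-4,4-dimethylcyclohexa-2,5-dien-1-one (2.1 equiv); 6 dimethyl 3-oxopentanedioate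
Product: 9 dimethyl 2,4-bis[(5-butanoyl-2,4-dihydroxy-3,3-dimethyl-6-oxocyclohexa-1,4-dien-1-yl)methyl]-3-oxopentanedioate (mixture of diastereomers), via methylene trione 7 (not isolated), via monoalkylated oxoglutarate 8 (not isolated)
Conditions: MeCN, 60 °C, N2 sweep; pH 4 wash
Reagents that add atoms: none
Why: Mannich-base alkylation of an active methylene compound by elimination-addition, in which zwitterionic 5 loses volatile dimethylamine on warming to give the quinone-methide-like acceptor 7, the oxoglutarate enol adds to it (Michael addition) first at one alpha carbon and then at the other, which is the more acidic and less hindered site of 8, and the two new methine stereocentres arise without control as a labile mixture that does not matter because both carbons become sp2 in step 6.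

Step 5
Reactants: 9 dimethyl 2,4-bis[(5-butanoyl-2,4-dihydroxy-3,3-dimethyl-6-oxocyclohexa-1,4-dien-1-yl)methyl]-3-oxopentanedioate
Product: 10 dimethyl 2,4-bis[(5-butanoyl-4-hydroxy-2-methoxy-3,3-dimethyl-6-oxocyclohexa-1,4-dien-1-yl)methyl]-3-oxopentanedioate (mixture of diastereomers)
Conditions: Me3SiCHN2 (2.1 equiv), toluene/MeOH, 0 °C
Reagents that add atoms: (trimethylsilyl)diazomethane, C[Si](C)(C)C=[N+]=[N-]
Why: O-methylation of an acid by a diazoalkane, for which the free vinylogous acid OH of each outer ring is a far better proton donor than the hydrogen-bonded acyl enol or the keto ester methines, so that two equivalents should stop at one enol ether per ring and C-alkylation at the substituted ring carbon is avoided.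

Step 6
Reactants: 10 dimethyl 2,4-bis[(5-butanoyl-4-hydroxy-2-methoxy-3,3-dimethyl-6-oxocyclohexa-1,4-dien-1-yl)methyl]-3-oxopentanedioate; 11 pentan-2-one
Product: 14 6,6'-[(5-butanoyl-2,4,6-trihydroxy-1,3-phenylene)bis(methylene)]bis(2-butanoyl-3-hydroxy-5-methoxy-4,4-dimethylcyclohexa-2,5-dien-1-one), via lithium pent-1-en-2-olate 12 (not isolated), via open-chain trioxo ester 13 (not isolated)
Conditions: (a) 10, LiN(iPr)2 (3.0 equiv), THF, -78 °C; (b) 11 (4 equiv), LiN(iPr)2 (4 equiv), THF, -78 °C, gives 12; (c) add (a) to (b), -78 to 0 °C; (d) MeOH, 0 °C to rt; cold 1 M HCl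
Reagents that add atoms: none
Why: Proposed new method: three equivalents of LiN(iPr)2 turn 10 into a trilithium salt in which both ring triketones and one keto ester half are enolates, so the ester of the other half is the only non-conjugated acyl group left, and the CH2 terminus of the kinetic enolate 12 adds to it and expels methoxide (bond B1-B2), the new B1 methylene of 13 being deprotonated at once by surplus 12. Methanol then destroys the strong bases and allows proton exchange along the chain, so that the diketonate carbon B1 meets the second ester in its non-enolised form and attacks it in a 6-(enolexo)-exo-trig Claisen closure (bond B1-B6), after which loss of methoxide and enolisation of the cyclohexanetrione give the hexasubstituted phloroglucinol ring B. The closest known reaction types are the crossed Claisen acylation of ketone lithium enolates by esters and by beta-keto ester monoanions and the base-induced Claisen cyclisation of 3,5,7-trioxo esters to acylphloroglucinols, and what is new is their union in one flask on a 2,4-dialkylated oxoglutarate. No stereocentre is formed, and the two labile methine centres of 10 become the sp2 atoms B3 and B5. Site selectivity on the ketone rests on kinetic deprotonation and is backed by the fact that only the methyl-side adduct has the hydrogens to lose on aromatisation, while Claisen folding should win over aldol folding, pyranone formation and methylene-side acylation because these are reversible in LiOMe/MeOH and the alkyl groups on B3 and B5 keep any aldol product from dehydrating to an arene. Rings A and C are shielded against the enolate as triketonate anions, methoxide exchange at their enol ethers and at the esters is degenerate, and the O-methyl groups keep the ring carbon at each bridge vinylic, so that neither retro-Michael loss of an arm nor scrambling of the methylene bridges can set in.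

Step 7
Reactants: 14 6,6'-[(5-butanoyl-2,4,6-trihydroxy-1,3-phenylene)bis(methylene)]bis(2-butanoyl-3-hydroxy-5-methoxy-4,4-dimethylcyclohexa-2,5-dien-1-one)
Product: 15 6,6'-[(5-butanoyl-2,4,6-trihydroxy-1,3-phenylene)bis(methylene)]bis(2-butanoyl-3,5-dihydroxy-4,4-dimethylcyclohexa-2,5-dien-1-one)
Conditions: BBr3 (8 equiv), CH2Cl2, -78 to 0 °C; ice water
Reagents that add atoms: none
Why: Lewis acid ether cleavage, in which BBr3 binds the carbonyl end of each vinylogous ester and bromide attacks the unhindered O-methyl carbon in an SN2 step, so that the crowded ring carbon next to CMe2 need not be approached and the cold, base-free medium gives the methylene bridges no chance to redistribute.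

**Compound list**
1 | phloroglucinol (benzene-1,3,5-triol) | Oc1cc(O)cc(O)c1 | starting material
2 | butanoyl chloride | CCCC(=O)Cl | starting material
3 | 1-(2,4,6-trihydroxyphenyl)butan-1-one | CCCC(=O)c1c(O)cc(O)cc1O | intermediate
4 | 2-butanoyl-3,5-dihydroxy-4,4-dimethylcyclohexa-2,5-dien-1-one | CCCC(=O)C1=C(O)C(C)(C)C(O)=CC1=O | intermediate
5 | 2-butanoyl-6-[(dimethylamino)methyl]-3,5-dihydroxy-4,4-dimethylcyclohexa-2,5-dien-1-one | CCCC(=O)C1=C(O)C(C)(C)C(O)=C(CN(C)C)C1=O | intermediate
6 | dimethyl 3-oxopentanedioate | COC(=O)CC(=O)CC(=O)OC | starting material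
7 | 2-butanoyl-3-hydroxy-4,4-dimethyl-6-methylidenecyclohex-2-ene-1,5-dione (not isolated) | CCCC(=O)C1=C(O)C(C)(C)C(=O)C(=C)C1=O | intermediate
8 | dimethyl 2-[(5-butanoyl-2,4-dihydroxy-3,3-dimethyl-6-oxocyclohexa-1,4-dien-1-yl)methyl]-3-oxopentanedioate (racemic, not isolated) | COC(=O)CC(=O)C(CC1=C(O)C(C)(C)C(O)=C(C(=O)CCC)C1=O)C(=O)OC | intermediate
9 | dimethyl 2,4-bis[(5-butanoyl-2,4-dihydroxy-3,3-dimethyl-6-oxocyclohexa-1,4-dien-1-yl)methyl]-3-oxopentanedioate (mixture of diastereomers, labile methines) | COC(=O)C(CC1=C(O)C(C)(C)C(O)=C(C(=O)CCC)C1=O)C(=O)C(CC1=C(O)C(C)(C)C(O)=C(C(=O)CCC)C1=O)C(=O)OC | intermediate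
10 | dimethyl 2,4-bis[(5-butanoyl-4-hydroxy-2-methoxy-3,3-dimethyl-6-oxocyclohexa-1,4-dien-1-yl)methyl]-3-oxopentanedioate (mixture of diastereomers, labile methines) | COC(=O)C(CC1=C(OC)C(C)(C)C(O)=C(C(=O)CCC)C1=O)C(=O)C(CC1=C(OC)C(C)(C)C(O)=C(C(=O)CCC)C1=O)C(=O)OC | intermediate
11 | pentan-2-one | CCCC(C)=O | starting material
12 | lithium pent-1-en-2-olate (not isolated) | [Li+].[O-]C(=C)CCC | intermediate
13 | methyl 2,4-bis[(5-butanoyl-4-hydroxy-2-methoxy-3,3-dimethyl-6-oxocyclohexa-1,4-dien-1-yl)methyl]-3,5,7-trioxodecanoate (present as lithium salts, drawn neutral, mixture of diastereomers, not isolated) | CCCC(=O)CC(=O)C(CC1=C(OC)C(C)(C)C(O)=C(C(=O)CCC)C1=O)C(=O)C(CC1=C(OC)C(C)(C)C(O)=C(C(=O)CCC)C1=O)C(=O)OC | intermediate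
14 | 6,6'-[(5-butanoyl-2,4,6-trihydroxy-1,3-phenylene)bis(methylene)]bis(2-butanoyl-3-hydroxy-5-methoxy-4,4-dimethylcyclohexa-2,5-dien-1-one) | CCCC(=O)C1=C(O)C(C)(C)C(OC)=C(Cc2c(O)c(CC3=C(OC)C(C)(C)C(O)=C(C(=O)CCC)C3=O)c(O)c(C(=O)CCC)c2O)C1=O | intermediate
15 | 6,6'-[(5-butanoyl-2,4,6-trihydroxy-1,3-phenylene)bis(methylene)]bis(2-butanoyl-3,5-dihydroxy-4,4-dimethylcyclohexa-2,5-dien-1-one), CNP0287270.0 | CCCC(=O)C1=C(O)C(C)(C)C(O)=C(Cc2c(O)c(CC3=C(O)C(C)(C)C(O)=C(C(=O)CCC)C3=O)c(O)c(C(=O)CCC)c2O)C1=O | target

Total step count: 7. Longest linear sequence: 7 steps (1, 3, 4, 5, 9, 10, 14, 15).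

**Steps most likely to fail**

Step 6. The enolate may act as a base toward the second methine of the keto diester instead of as a nucleophile. The hindered ester may acylate too slowly, or the open chain may suffer retro-Claisen cleavage before it folds. Fallback: ring B is taken ready-made and the bridges are formed by known methylene-bridge chemistry. The sequence sets out from 3 and 5. Warming 3 with one equivalent of 5 (dioxane, 60 to 80 °C) uses the same Mannich-base elimination-addition through 7 as in step 4, now with a phloroglucinol ring carbon as the Michael donor. It should give 2-butanoyl-6-[(3-butanoyl-2,4,6-trihydroxyphenyl)methyl]-3,5-dihydroxy-4,4-dimethylcyclohexa-2,5-dien-1-one F1. A second equivalent of 5 then reacts at the last free ring carbon and brings the sequence back to the route at 15.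

Step 4. Retro-Mannich cleavage may free a ring carbon that captures the methylene trione, which leads to self-dimerisation of the outer ring. The second alkylation may go to the carbon that is already substituted. The adduct may also close through an enol oxygen onto the central ketone or an ester. Fallback: the donor and acceptor roles are exchanged. Setting out from 6, a double Mannich reaction (CH2O, Me2NH, MeOH, 0 °C) should give dimethyl 2,4-bis[(dimethylamino)methyl]-3-oxopentanedioate F2. Warmed with two equivalents of 4, it should hand over its two CH2 groups by amine loss and Michael addition of ring carbon C6 of 4. The sequence comes back to the route at 9.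

Step 5. Poor discrimination between the free and the chelated enol, or between the two oxygens of one vinylogous acid, would leave a set of partly methylated isomers. Fallback: all four enols are protected covalently in place of the mixed covalent and anionic shielding.
- Setting out from 9, excess Me3OBF4 with a hindered amine base should give dimethyl 2,4-bis[(5-butanoyl-2,4-dimethoxy-3,3-dimethyl-6-oxocyclohexa-1,4-dien-1-yl)methyl]-3-oxopentanedioate F3.
- F3 needs only one equivalent of LiN(iPr)2 before it meets 12. The same acylation and ring closure should lead through methyl 2,4-bis[(5-butanoyl-2,4-dimethoxy-3,3-dimethyl-6-oxocyclohexa-1,4-dien-1-yl)methyl]-3,5,7-trioxodecanoate F4 to 6,6'-[(5-butanoyl-2,4,6-trihydroxy-1,3-phenylene)bis(methylene)]bis(2-butanoyl-3,5-dimethoxy-4,4-dimethylcyclohexa-2,5-dien-1-one) F5.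
- The four enol ethers of F5 are cleaved with BBr3 as in step 7. Any positional isomers converge there, and the sequence comes back to the route at 15.

**Further compounds**
F1 | step 6 | 2-butanoyl-6-[(3-butanoyl-2,4,6-trihydroxyphenyl)methyl]-3,5-dihydroxy-4,4-dimethylcyclohexa-2,5-dien-1-one | CCCC(=O)c1c(O)cc(O)c(CC2=C(O)C(C)(C)C(O)=C(C(=O)CCC)C2=O)c1O
F2 | step 4 | dimethyl 2,4-bis[(dimethylamino)methyl]-3-oxopentanedioate (mixture of diastereomers) | COC(=O)C(CN(C)C)C(=O)C(CN(C)C)C(=O)OC
F3 | step 5 | dimethyl 2,4-bis[(5-butanoyl-2,4-dimethoxy-3,3-dimethyl-6-oxocyclohexa-1,4-dien-1-yl)methyl]-3-oxopentanedioate (mixture of diastereomers) | COC(=O)C(CC1=C(OC)C(C)(C)C(OC)=C(C(=O)CCC)C1=O)C(=O)C(CC1=C(OC)C(C)(C)C(OC)=C(C(=O)CCC)C1=O)C(=O)OC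
F4 | step 5 | methyl 2,4-bis[(5-butanoyl-2,4-dimethoxy-3,3-dimethyl-6-oxocyclohexa-1,4-dien-1-yl)methyl]-3,5,7-trioxodecanoate (mixture of diastereomers) | CCCC(=O)CC(=O)C(CC1=C(OC)C(C)(C)C(OC)=C(C(=O)CCC)C1=O)C(=O)C(CC1=C(OC)C(C)(C)C(OC)=C(C(=O)CCC)C1=O)C(=O)OC
F5 | step 5 | 6,6'-[(5-butanoyl-2,4,6-trihydroxy-1,3-phenylene)bis(methylene)]bis(2-butanoyl-3,5-dimethoxy-4,4-dimethylcyclohexa-2,5-dien-1-one) | CCCC(=O)C1=C(OC)C(C)(C)C(OC)=C(Cc2c(O)c(CC3=C(OC)C(C)(C)C(OC)=C(C(=O)CCC)C3=O)c(O)c(C(=O)CCC)c2O)C1=O
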